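**Retrosynthetic overview**
1. Target ⇐ ortho-bromination of 3,5-dibromo-2-(3,5-dibromo-2-methoxyphenoxy)phenol; the fifth bromine enters next to the free OH.
2. That phenol ⇐ Baeyer–Villiger (Dakin-type) oxidation of the matching 2-aryloxybenzaldehyde; CHO is a latent OH, so the two ring B oxygens are never both free.
3. Key disconnection, the diaryl ether C–O bond: 3,5-dibromosalicylaldehyde phenoxide plus ring A as an aryl cation equivalent (an aryl(phenyl)iodonium salt). The anisole ortho carbon, innately nucleophilic like the phenol oxygen, reacts with reversed polarity.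
4. Iodonium salt ⇐ 2,4-dibromoanisole by C–H substitution with the trivalent-iodine electrophile from PhI(OAc)2 and TfOH.
5. No ring is formed: both benzene rings are bought, with four of the five bromines already in place.

Assumption: the target is achiral (no stereocentre), so no enantiocontrol is needed; every C–C bond lies inside a purchased benzene ring, so the strategic bond is the diaryl ether C–O bond.

**Route**

Step 1
Reactants: 1 2,4-dibromoanisole (2,4-dibromo-1-methoxybenzene)
Product: 2 (3,5-dibromo-2-methoxyphenyl)(phenyl)iodonium trifluoromethanesulfonate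
Conditions: PhI(OAc)2 (1.0 equiv), TfOH (2.0 equiv), CH2Cl2, 0 °C, 30 min; then 1 (1.05 equiv), 0 °C → rt; concentrate, triturate with Et2O
Reagents that add atoms: (diacetoxyiodo)benzene, CC(=O)OI(OC(C)=O)c1ccccc1; trifluoromethanesulfonic acid, OS(=O)(=O)C(F)(F)F
Why: Electrophilic aromatic substitution by a trivalent-iodine electrophile (the usual arene plus PhI(OAc)2/TfOH synthesis of aryl(phenyl)iodonium triflates): TfOH turns PhI(OAc)2 into a strongly electrophilic iodine triflate that attacks 1 at C6, the only free position ortho or para to OMe, and the triflate salt is isolated by trituration.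

Step 2
Reactants: 2 (3,5-dibromo-2-methoxyphenyl)(phenyl)iodonium trifluoromethanesulfonate; 3 3,5-dibromo-2-hydroxybenzaldehyde (3,5-dibromosalicylaldehyde)
Product: 5 3,5-dibromo-2-(3,5-dibromo-2-methoxyphenoxy)benzaldehyde, via potassium phenoxide 4 (not isolated)
Conditions: 3, KOt-Bu (1.05 equiv), THF, 0 °C, 15 min; then 2 (1.2 equiv), 40 °C
Reagents that add atoms: none
Why: Metal-free O-arylation of a phenoxide by a diaryliodonium salt (ligand exchange at trivalent iodine, then ligand coupling): the ring A aryl is transferred in preference to phenyl because it is the more electron-poor group (two Br meta to iodine) and the ortho-substituted one, iodobenzene leaves, the preformed weakly basic phenoxide can react only at oxygen because its ortho and para carbons are substituted, and without a transition metal the C–Br bonds and the aldehyde are untouched.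

Step 3
Reactants: 5 3,5-dibromo-2-(3,5-dibromo-2-methoxyphenoxy)benzaldehyde
Product: 7 3,5-dibromo-2-(3,5-dibromo-2-methoxyphenoxy)phenol, via aryl formate 6 (not isolated)
Conditions: mCPBA (2 equiv), CH2Cl2, 40 °C; aq Na2S2O3/NaHCO3 wash; then Et3N (0.2 equiv), MeOH, rt
Reagents that add atoms: mCPBA (3-chloroperoxybenzoic acid), OOC(=O)c1cccc(Cl)c1
Why: Baeyer–Villiger (Dakin-type) oxidation: the ortho-aryloxy group makes the aryl ring migrate in the Criegee adduct, as in the standard conversion of 2-aryloxybenzaldehydes into 2-aryloxyphenols, and the resulting formate 6 is cleaved by mild methanolysis.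

Step 4
Reactants: 7 3,5-dibromo-2-(3,5-dibromo-2-methoxyphenoxy)phenol
Product: 8 2,3,5-tribromo-6-(3,5-dibromo-2-methoxyphenoxy)phenol (target)
Conditions: NBS (1.05 equiv), i-Pr2NH (0.1 equiv), CH2Cl2, 0 °C → rt
Reagents that add atoms: N-bromosuccinimide, O=C1CCC(=O)N1Br
Why: Amine-catalysed ortho-selective bromination of a phenol: the N-bromoamine formed from NBS and i-Pr2NH hydrogen-bonds to the OH and delivers bromine to the one free ortho carbon, while the para carbon is shielded between two bromines and ring A, which has no free OH, is far less reactive.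

**Compound list**

1 | 2,4-dibromoanisole | COc1ccc(Br)cc1Br | starting material
2 | (3,5-dibromo-2-methoxyphenyl)(phenyl)iodonium trifluoromethanesulfonate | COc1c(Br)cc(Br)cc1[I+]c1ccccc1.[O-]S(=O)(=O)C(F)(F)F | intermediate
3 | 3,5-dibromo-2-hydroxybenzaldehyde | O=Cc1cc(Br)cc(Br)c1O | starting material
4 | potassium 2,4-dibromo-6-formylphenolate | O=Cc1cc(Br)cc(Br)c1[O-].[K+] | intermediate (not isolated)
5 | 3,5-dibromo-2-(3,5-dibromo-2-methoxyphenoxy)benzaldehyde | COc1c(Br)cc(Br)cc1Oc1c(Br)cc(Br)cc1C=O | intermediate
6 | 3,5-dibromo-2-(3,5-dibromo-2-methoxyphenoxy)phenyl formate | COc1c(Br)cc(Br)cc1Oc1c(Br)cc(Br)cc1OC=O | intermediate (not isolated)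
7 | 3,5-dibromo-2-(3,5-dibromo-2-methoxyphenoxy)phenol | COc1c(Br)cc(Br)cc1Oc1c(Br)cc(Br)cc1O | intermediate
8 | 2,3,5-tribromo-6-(3,5-dibromo-2-methoxyphenoxy)phenol | COc1c(Br)cc(Br)cc1Oc1c(Br)cc(Br)c(Br)c1O | target

**Totals**

Total step count: 4. Longest linear sequence: 4 (1 → 2 → 5 → 7 → 8); 3 is a purchased coupling partner.

**Steps most likely to fail, with fallbacks**

Step 2. The hindered, electron-poor phenoxide may react slowly, and part of the salt may transfer phenyl instead of the ring A aryl. The fallback keeps ring A as the electrophile but as a metal carbenoid: it sets out from 3 and comes back at 5. 2-Amino-4,6-dibromophenol F1 is diazotised (NaNO2, aq H2SO4, 0 °C, then NaOAc) to the quinone diazide 2,4-dibromo-6-diazocyclohexa-2,4-dien-1-one F2. Slow addition of F2 to excess 3 with Rh2(OAc)4 (1 mol%) in 1,2-dichloroethane at 60 °C should give, by O–H insertion of the rhodium carbenoid and tautomerisation, 3,5-dibromo-2-(3,5-dibromo-2-hydroxyphenoxy)benzaldehyde F3. This insertion with a phenol is proposed by analogy with carbenoid O–H insertions, not a documented case. Methylation of F3 (MeI, K2CO3, acetone) gives 5.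

Step 3. The ring carrying two bromines and an electron-poor aryloxy group may migrate too slowly, so that hydride migration gives the benzoic acid. The fallback carries the second oxygen as a removable ether from the start and needs no oxidation: it sets out from 2 and comes back at 7. 2-(Propan-2-yloxy)phenol F4 is brominated ortho and then para to the OH (NBS, 2.1 equiv, i-Pr2NH, 0.2 equiv, CH2Cl2, 0 °C → rt) to give 2,4-dibromo-6-(propan-2-yloxy)phenol F5; the amine-catalysed conditions keep the bromination under the control of the free OH and not of the ether. Deprotonation (KOt-Bu, THF) gives potassium 2,4-dibromo-6-(propan-2-yloxy)phenolate F6, which is arylated by 2 as in step 2 to give 1,5-dibromo-3-[2,4-dibromo-6-(propan-2-yloxy)phenoxy]-2-methoxybenzene F7. BCl3 (CH2Cl2, −20 → 0 °C) removes the isopropyl group in the presence of the methyl ether and gives 7.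

Step 4. Bromination may go partly to the para carbon or over-brominate. The fallback installs this bromine before the coupling: it sets out from 2 and comes back at 8. 2-Bromo-6-hydroxybenzaldehyde F8 is dibrominated ortho and para to the OH (Br2, 2 equiv, NaOAc, AcOH) to give 3,5,6-tribromo-2-hydroxybenzaldehyde F9. Its salt, potassium 3,4,6-tribromo-2-formylphenolate F10 (KOt-Bu, THF), is arylated by 2 to give 2,3,5-tribromo-6-(3,5-dibromo-2-methoxyphenoxy)benzaldehyde F11. Baeyer–Villiger oxidation (mCPBA, CH2Cl2, 40 °C) gives 2,3,5-tribromo-6-(3,5-dibromo-2-methoxyphenoxy)phenyl formate F12, and methanolysis (Et3N, MeOH) gives 8 directly. This oxidation is on a more electron-poor ring than in step 3, so it carries the same risk in a sharper form.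

**Further compounds**

F1 | step 2 | 2-amino-4,6-dibromophenol | Nc1cc(Br)cc(Br)c1O
F2 | step 2 | 2,4-dibromo-6-diazocyclohexa-2,4-dien-1-one | [N-]=[N+]=C1C=C(Br)C=C(Br)C1=O
F3 | step 2 | 3,5-dibromo-2-(3,5-dibromo-2-hydroxyphenoxy)benzaldehyde | O=Cc1cc(Br)cc(Br)c1Oc1cc(Br)cc(Br)c1O
F4 | step 3 | 2-(propan-2-yloxy)phenol | CC(C)Oc1ccccc1O
F5 | step 3 | 2,4-dibromo-6-(propan-2-yloxy)phenol | CC(C)Oc1cc(Br)cc(Br)c1O
F6 | step 3 | potassium 2,4-dibromo-6-(propan-2-yloxy)phenolate | CC(C)Oc1cc(Br)cc(Br)c1[O-].[K+]
F7 | step 3 | 1,5-dibromo-3-[2,4-dibromo-6-(propan-2-yloxy)phenoxy]-2-methoxybenzene | COc1c(Br)cc(Br)cc1Oc1c(Br)cc(Br)cc1OC(C)C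
F8 | step 4 | 2-bromo-6-hydroxybenzaldehyde | O=Cc1c(O)cccc1Br
F9 | step 4 | 3,5,6-tribromo-2-hydroxybenzaldehyde | O=Cc1c(O)c(Br)cc(Br)c1Br
F10 | step 4 | potassium 3,4,6-tribromo-2-formylphenolate | O=Cc1c([O-])c(Br)cc(Br)c1Br.[K+]
F11 | step 4 | 2,3,5-tribromo-6-(3,5-dibromo-2-methoxyphenoxy)benzaldehyde | COc1c(Br)cc(Br)cc1Oc1c(Br)cc(Br)c(Br)c1C=O
F12 | step 4 | 2,3,5-tribromo-6-(3,5-dibromo-2-methoxyphenoxy)phenyl formate | COc1c(Br)cc(Br)cc1Oc1c(Br)cc(Br)c(Br)c1OC=O
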